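**Plan**
- Retrosynthesis: the C10 and C12 formyl groups come from a diol. The C1–C10 bond and the C8=C9 olefin come from a Wittig–Still [2,3] shift of a C8 stannylmethyl ether. The ring bond C8–C9 comes from an intramolecular Nozaki–Hiyama–Kishi reaction, C2–C3 from a Marshall allenylindium propargylation, C1′–C2 from an Evans syn-aldol, and the C5 methyl and C6–C7 from carboalumination/ethylene oxide.
- Feature used: C1 is a ring methine that carries one carbon (C10) and lies allylic to the ring-cis C8=C9 olefin. This is the homoallylic alcohol pattern left when an O–CH2 carbanion on C8 crosses a C9=C1 olefin.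
- Forward order: imide 9 and ynal 13 give mesylate 19; alkyne 20 gives aldehyde 26; 19 and 26 give the open chain 28; the alkyne becomes the (Z)-iodoalkene; the only ring (nine-membered) closes in step 21; the [2,3] shift follows, then five end-game steps.
- Stereochemistry: C1′ and the mesylate carbinol come from the (S)-benzyloxazolidinone aldol. C2 and C3 come from the mesylate through the (M)-allenylindium (anti addition). C8 comes from CBS reduction, and C1 from C8 by suprafacial transfer. 5E comes from syn-carboalumination and the ring-cis C9=C1 from trans-hydrostannation.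

Key step: step 25

Remark: locants C1–C12 and C1′ are those of the target (ring C1–C9, C10 on C1, C12 on C9, C11 = CH2O on C1′). The target is taken as the open hydroxy dialdehyde, which is reasonable because C3–OH and the C1 formyl are trans on the ring and cannot bridge to a lactol. From compound 27 on, names use these locants and the SMILES define the configuration.

**Step 1**
Reactants: 1 5-bromo-2-methylpent-2-ene; 2 dimethyl malonate
Product: 4 dimethyl 2-(4-methylpent-3-en-1-yl)malonate, via sodium dimethyl malonate 3 (not isolated)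
Conditions: NaH, 2 (2.5 equiv), THF/DMF, 0 °C; then 1, 60 °C
Reagents that add atoms: none
Why: Malonic ester alkylation, in which the soft malonate anion should displace the primary homoallylic bromide by SN2 with little E2, the excess of 2 suppressing dialkylation.

**Step 2**
Reactants: 4 dimethyl 2-(4-methylpent-3-en-1-yl)malonate
Product: 6 6-methylhept-5-enoic acid, via 2-(4-methylpent-3-en-1-yl)malonic acid 5 (not isolated)
Conditions: KOH, EtOH/H2O, reflux; HCl to pH 1; crude diacid neat, 150 °C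
Reagents that add atoms: potassium hydroxide [K+].[OH-]
Why: Saponification and thermal decarboxylation (malonic ester synthesis) should leave the isolated trisubstituted olefin untouched.

**Step 3**
Reactants: 6 6-methylhept-5-enoic acid; 7 (S)-4-benzyloxazolidin-2-one
Product: 9 (S)-4-benzyl-3-(6-methylhept-5-enoyl)oxazolidin-2-one, via mixed pivalic anhydride 8 (not isolated)
Conditions: PivCl, Et3N, THF, −20 °C; then LiCl, 7, −20 °C → rt
Reagents that add atoms: none
Why: Mixed-anhydride N-acylation of the oxazolidinone under LiCl/Et3N activation avoids strong base and an acid chloride.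

**Step 4**
Reactants: 10 propargyl alcohol
Product: 11 triethyl(prop-2-yn-1-yloxy)silane
Conditions: TESCl, imidazole, CH2Cl2, 0 °C
Reagents that add atoms: chlorotriethylsilane CC[Si](Cl)(CC)CC
Why: Standard O-silylation; the TES ether can later be removed beside a secondary TBS ether.

**Step 5**
Reactants: 11 triethyl(prop-2-yn-1-yloxy)silane
Product: 13 4-(triethylsilyloxy)but-2-ynal, via lithium acetylide 12 (not isolated)
Conditions: n-BuLi, THF, −78 °C; DMF, −78 → 0 °C; inverse quench into aq. KH2PO4/MTBE, 0 °C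
Reagents that add atoms: N,N-dimethylformamide CN(C)C=O
Why: Formylation of a lithium acetylide with DMF, the buffered inverse quench releasing the ynal without conjugate addition of dimethylamine.

**Step 6**
Reactants: 9 (S)-4-benzyl-3-(6-methylhept-5-enoyl)oxazolidin-2-one; 13 4-(triethylsilyloxy)but-2-ynal
Product: 15 (S)-4-benzyl-3-[(2S,3S)-3-hydroxy-2-(4-methylpent-3-en-1-yl)-6-(triethylsilyloxy)hex-4-ynoyl]oxazolidin-2-one, via (Z)-dibutylboron enolate 14 (not isolated)
Conditions: Bu2BOTf, Et3N, CH2Cl2, −78 → 0 °C; 13, −78 → 0 °C; pH 7 buffer, MeOH, 30% H2O2, 0 °C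
Reagents that add atoms: none
Why: Evans syn-aldol through the (Z)-boron enolate and a Zimmerman–Traxler transition state, the (S)-auxiliary setting C1′ (2S) and the propargylic carbinol (3S) in one operation.

**Step 7**
Reactants: 15 aldol adduct
Product: 16 (2R,3S)-2-(4-methylpent-3-en-1-yl)-6-(triethylsilyloxy)hex-4-yne-1,3-diol
Conditions: LiBH4, MeOH (1 equiv), THF, 0 °C
Reagents that add atoms: none
Why: Reductive cleavage of the N-acyloxazolidinone with lithium borohydride gives the 1,3-diol and returns the auxiliary without touching the stereocentres.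

**Step 8**
Reactants: 16 diol
Product: 18 (4S,5R)-5-[(4-methoxybenzyloxy)methyl]-9-methyl-1-(triethylsilyloxy)dec-8-en-2-yn-4-ol, via dibutylstannylene acetal 17 (not isolated)
Conditions: Bu2SnO, toluene, reflux (Dean–Stark); then PMBCl, Bu4NI (cat.), 90 °C
Reagents that add atoms: 4-methoxybenzyl chloride COc1ccc(CCl)cc1
Why: Stannylene-acetal-mediated regioselective O-alkylation, in which the primary oxygen of the six-membered stannylene is expected to be alkylated and the propargylic hydroxyl left free.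

**Step 9**
Reactants: 18 propargylic alcohol
Product: 19 (4S,5R)-5-[(4-methoxybenzyloxy)methyl]-9-methyl-1-(triethylsilyloxy)dec-8-en-2-yn-4-yl methanesulfonate
Conditions: MsCl, Et3N, CH2Cl2, −78 → 0 °C; used without chromatography
Reagents that add atoms: methanesulfonyl chloride CS(Cl)(=O)=O
Why: Mesylation proceeds with retention at the carbinol and gives the (S)-propargylic mesylate needed for the allenylmetal step.

**Step 10**
Reactants: 20 tert-butyl(but-3-yn-1-yloxy)dimethylsilane
Product: 23 (E)-6-(tert-butyldimethylsilyloxy)-4-methylhex-3-en-1-ol, via alkenyldimethylalane 21 (not isolated), via lithium alkenylaluminate 22 (not isolated)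
Conditions: Me3Al, Cp2ZrCl2 (0.25 equiv), CH2Cl2, 0 °C → rt; then n-BuLi, hexane/THF, −30 °C; ethylene oxide, −30 °C → rt
Reagents that add atoms: trimethylaluminium C[Al](C)C; ethylene oxide C1CO1
Why: Negishi zirconium-catalysed syn-methylalumination followed by opening of ethylene oxide by the alkenylaluminate with retention fixes the 5E trisubstituted olefin and adds C7–C8.

**Step 11**
Reactants: 23 homoallylic alcohol
Product: 24 (E)-6-(tert-butyldimethylsilyloxy)-4-methylhex-3-en-1-yl pivalate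
Conditions: PivCl, pyridine, DMAP (cat.), CH2Cl2, 0 °C → rt
Reagents that add atoms: pivaloyl chloride CC(C)(C)C(Cl)=O
Why: Acylation gives a C8 ester that survives the organoindium, silylation and stannylation steps and is later removed reductively.

**Step 12**
Reactants: 24 pivalate silyl ether
Product: 25 (E)-6-hydroxy-4-methylhex-3-en-1-yl pivalate
Conditions: CSA (cat.), MeOH, 0 °C
Reagents that add atoms: none
Why: Acid-catalysed methanolysis of a primary TBS ether is fast under conditions that leave the pivalate and the olefin alone.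

**Step 13**
Reactants: 25 hydroxy pivalate
Product: 26 (E)-4-methyl-6-oxohex-3-en-1-yl pivalate
Conditions: DMP, pyridine, CH2Cl2, 0 °C; used at once
Reagents that add atoms: none
Why: Dess–Martin oxidation under buffered, base-free conditions should give the β,γ-unsaturated aldehyde without migration of the olefin into conjugation.

**Step 14**
Reactants: 19 propargylic mesylate; 26 (E)-4-methyl-6-oxohex-3-en-1-yl pivalate
Product: 28 open-chain anti adduct (C1′S,C2R,C3S), via (M)-allenylindium 27 (not isolated)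
Conditions: Pd(dppf)Cl2 (5 mol %), InI (1.5 equiv), THF/HMPA 3:1, rt
Reagents that add atoms: none
Why: Marshall propargylation, in which anti SN2′ attack of Pd(0) on the (S)-mesylate and transmetalation give the (M)-allenylindium, which adds to the aldehyde through a cyclic SE2′ transition state so that C2 (R) follows from the mesylate configuration and C3 (S) from the anti arrangement.

**Step 15**
Reactants: 28 anti adduct
Product: 29 C3 tert-butyldimethylsilyl ether of 28
Conditions: TBSOTf, 2,6-lutidine, CH2Cl2, −78 → 0 °C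
Reagents that add atoms: tert-butyldimethylsilyl triflate CC(C)(C)[Si](C)(C)OS(=O)(=O)C(F)(F)F
Why: Silylation with the triflate protects the hindered C3 hydroxyl, which would otherwise compete as a directing group in step 17.

**Step 16**
Reactants: 29 bis-silyl ether
Product: 30 C12 propargylic alcohol (C3–OTBS retained)
Conditions: PPTS, MeOH/CH2Cl2, 0 °C
Reagents that add atoms: none
Why: Mild acidic methanolysis removes the primary propargylic TES ether far faster than the hindered secondary TBS ether.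

**Step 17**
Reactants: 30 propargylic alcohol
Product: 32 (Z)-C9 iodoalkene with free C12–OH, via (Z)-alkenylstannane 31 (not isolated)
Conditions: [Cp*RuCl]4 (2.5 mol %), Bu3SnH, CH2Cl2, rt; then I2, 0 °C
Reagents that add atoms: iodine II
Why: Hydroxyl-directed ruthenium-catalysed trans-hydrostannation places tin on C9 next to the carbinol and hydrogen trans to it on C1, and iododestannylation with retention gives the iodoalkene with iodine cis to C2.

**Step 18**
Reactants: 32 iodo allylic alcohol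
Product: 33 C12 triisopropylsilyl ether of 32
Conditions: TIPSOTf, 2,6-lutidine, CH2Cl2, −78 °C
Reagents that add atoms: triisopropylsilyl triflate CC(C)[Si](OS(=O)(=O)C(F)(F)F)(C(C)C)C(C)C
Why: Silylation with a bulky group is chosen because O12 later sits 1,3 to the C8 alkoxide of step 24, where a smaller silyl group could migrate.

**Step 19**
Reactants: 33 iodo pivalate
Product: 34 C8 primary alcohol
Conditions: DIBAL-H, CH2Cl2, −78 °C; Rochelle salt
Reagents that add atoms: none
Why: Reductive cleavage of the pivalate at low temperature leaves the alkenyl iodide, silyl ethers and PMB ether intact.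

**Step 20**
Reactants: 34 iodo alcohol
Product: 35 C8 aldehyde (β,γ-unsaturated) bearing the (Z)-C9 iodoalkene
Conditions: DMP, pyridine, CH2Cl2, 0 °C; used at once
Reagents that add atoms: none
Why: Dess–Martin oxidation gives the sensitive aldehyde under buffered conditions that avoid olefin migration.

**Step 21**
Reactants: 35 iodo aldehyde
Product: 37 nine-membered ring dienol (C8 epimers), via alkenylchromium(III) species 36 (not isolated)
Conditions: CrCl2 (10 equiv), NiCl2 (2 mol % of Cr), degassed DMSO/THF, 0.002 M, rt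
Reagents that add atoms: none
Why: Intramolecular Nozaki–Hiyama–Kishi reaction, in which the nickel-derived alkenylchromium adds chemoselectively to the aldehyde at high dilution and closes the nine-membered ring at C8–C9 with retention of the cis alkene; the C8 configuration is corrected in steps 22 and 23.

**Step 22**
Reactants: 37 ring dienol
Product: 38 ring dienone (C8 ketone)
Conditions: DMP, pyridine, CH2Cl2, 0 °C
Reagents that add atoms: none
Why: Dess–Martin oxidation of the allylic alcohol converges both C8 epimers on one enone.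

**Step 23**
Reactants: 38 ring dienone
Product: 39 (8S)-ring dienol
Conditions: (R)-Me-CBS (0.3 equiv), catecholborane, toluene, −78 °C
Reagents that add atoms: none
Why: Corey–Bakshi–Shibata reduction, in which the α-branched alkenyl group C9 acts as the large substituent and C7H2 as the small one, so the (R)-catalyst should deliver hydride to give the (8S) alcohol.

**Step 24**
Reactants: 39 (8S)-ring dienol
Product: 41 C8 (tributylstannyl)methyl ether, via potassium alkoxide 40 (not isolated)
Conditions: KH, 18-crown-6 (cat.), THF, 0 °C; Bu3SnCH2I, 0 °C → rt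
Reagents that add atoms: tributyl(iodomethyl)stannane CCCC[Sn](CI)(CCCC)CCCC
Why: Williamson etherification of the potassium alkoxide with the iodomethylstannane gives the rearrangement precursor.

**Step 25**
Reactants: 41 C8 (tributylstannyl)methyl ether
Product: 43 C10 alcohol (1R,2R,3S,1′S; 5E,8E), via α-alkoxymethyllithium 42 (not isolated)
Conditions: n-BuLi (2.5 equiv), THF, −78 → −40 °C; H2O quench at −78 °C
Reagents that add atoms: none
Why: Wittig–Still rearrangement: tin–lithium exchange on 41 gives the unstabilised α-alkoxymethyllithium 42, which undergoes a concerted suprafacial [2,3]-sigmatropic shift through a five-membered envelope transition state, bonding its carbon to C1 while the C8–O bond breaks and the olefin moves from C9=C1 to C8=C9. The closest known reaction type is the rearrangement of stannylmethyl ethers of cyclic allylic alcohols with 1,3-transfer of chirality. No ring is formed; the nine-membered ring is a spectator that fixes the new C8=C9 olefin as ring-cis. The one new stereocentre, C1 (R), is controlled by the (8S) carbinol, because the carbanion can only reach the face of C9=C1 that carries the C8–O bond. The step needs [2,3] over [1,2] migration and over simple protonation of 42, which the low temperature, the unhindered CH terminus C1 and the absence of an anion-stabilising group should secure, and the C12 TIPS ether is too hindered to migrate to the new alkoxide.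

**Step 26**
Reactants: 43 C10 alcohol
Product: 44 C10 triethylsilyl ether
Conditions: TESCl, imidazole, DMAP (cat.), CH2Cl2, 0 °C
Reagents that add atoms: chlorotriethylsilane CC[Si](Cl)(CC)CC
Why: Silylation masks C10–OH so that C11 becomes the only free hydroxyl after the next step.

**Step 27**
Reactants: 44 fully protected ring diene
Product: 45 C11 primary alcohol
Conditions: DDQ, CH2Cl2/pH 7 buffer 10:1, 0 °C
Reagents that add atoms: none
Why: Oxidative cleavage of the 4-methoxybenzyl ether by DDQ under buffered conditions spares the silyl ethers and isolated olefins.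

**Step 28**
Reactants: 45 C11 alcohol
Product: 46 C11 acetate
Conditions: Ac2O, pyridine, DMAP (cat.), CH2Cl2, 0 °C
Reagents that add atoms: acetic anhydride CC(=O)OC(C)=O
Why: Standard acetylation of the only free hydroxyl.

**Step 29**
Reactants: 46 tris-silyl acetate
Product: 47 C3,C10,C12 triol acetate
Conditions: HF·pyridine, pyridine, THF, 0 °C → rt
Reagents that add atoms: none
Why: Fluoride-mediated desilylation under buffered acidic conditions removes all three silyl groups without acetate migration or hydrolysis.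

**Step 30**
Reactants: 47 triol acetate
Product: 48 target CNP0284729.1
Conditions: TEMPO (0.2 equiv), PhI(OAc)2 (2.4 equiv), CH2Cl2, rt
Reagents that add atoms: none
Why: TEMPO/diacetoxyiodobenzene oxidation is selective for the primary allylic (C12) and primary (C10) alcohols over the hindered secondary C3–OH, so the labile C1 formyl stereocentre is generated last, under mildly acidic conditions, with no later handling.

**Compound list**
1 | 5-bromo-2-methylpent-2-ene | CC(C)=CCCBr | starting material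
2 | dimethyl malonate | COC(=O)CC(=O)OC | starting material
3 | sodium dimethyl malonate | [Na+].COC(=O)[CH-]C(=O)OC | intermediate
4 | dimethyl 2-(4-methylpent-3-en-1-yl)malonate | COC(=O)C(CCC=C(C)C)C(=O)OC | intermediate
5 | 2-(4-methylpent-3-en-1-yl)malonic acid | OC(=O)C(CCC=C(C)C)C(=O)O | intermediate
6 | 6-methylhept-5-enoic acid | CC(C)=CCCCC(=O)O | intermediate
7 | (S)-4-benzyloxazolidin-2-one | O=C1N[C@@H](Cc2ccccc2)CO1 | starting material
8 | 6-methylhept-5-enoic pivalic anhydride | CC(C)=CCCCC(=O)OC(=O)C(C)(C)C | intermediate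
9 | (S)-4-benzyl-3-(6-methylhept-5-enoyl)oxazolidin-2-one | CC(C)=CCCCC(=O)N1[C@@H](Cc2ccccc2)COC1=O | intermediate
10 | propargyl alcohol | C#CCO | starting material
11 | triethyl(prop-2-yn-1-yloxy)silane | C#CCO[Si](CC)(CC)CC | intermediate
12 | [3-(triethylsilyloxy)prop-1-yn-1-yl]lithium | [Li]C#CCO[Si](CC)(CC)CC | intermediate
13 | 4-(triethylsilyloxy)but-2-ynal | O=CC#CCO[Si](CC)(CC)CC | intermediate
14 | (Z)-dibutylboron enolate of 9 | CCCCB(CCCC)O/C(=C\CCC=C(C)C)N1[C@@H](Cc2ccccc2)COC1=O | intermediate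
15 | (S)-4-benzyl-3-[(2S,3S)-3-hydroxy-2-(4-methylpent-3-en-1-yl)-6-(triethylsilyloxy)hex-4-ynoyl]oxazolidin-2-one | CC[Si](CC)(CC)OCC#C[C@@H](O)[C@H](CCC=C(C)C)C(=O)N1[C@@H](Cc2ccccc2)COC1=O | intermediate
16 | (2R,3S)-2-(4-methylpent-3-en-1-yl)-6-(triethylsilyloxy)hex-4-yne-1,3-diol | CC[Si](CC)(CC)OCC#C[C@@H](O)[C@H](CCC=C(C)C)CO | intermediate
17 | 2,2-dibutyl-1,3,2-dioxastanninane (stannylene acetal) of 16 | CC[Si](CC)(CC)OCC#C[C@H]1O[Sn](CCCC)(CCCC)OC[C@H]1CCC=C(C)C | intermediate
18 | (4S,5R)-5-[(4-methoxybenzyloxy)methyl]-9-methyl-1-(triethylsilyloxy)dec-8-en-2-yn-4-ol | CC[Si](CC)(CC)OCC#C[C@@H](O)[C@H](CCC=C(C)C)COCc1ccc(OC)cc1 | intermediate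
19 | (4S,5R)-5-[(4-methoxybenzyloxy)methyl]-9-methyl-1-(triethylsilyloxy)dec-8-en-2-yn-4-yl methanesulfonate | CC[Si](CC)(CC)OCC#C[C@@H](OS(C)(=O)=O)[C@H](CCC=C(C)C)COCc1ccc(OC)cc1 | intermediate
20 | tert-butyl(but-3-yn-1-yloxy)dimethylsilane | C#CCCO[Si](C)(C)C(C)(C)C | starting material
21 | (E)-[4-(tert-butyldimethylsilyloxy)-2-methylbut-1-en-1-yl]dimethylalane | C[Al](C)/C=C(\C)CCO[Si](C)(C)C(C)(C)C | intermediate
22 | lithium butyl[(E)-4-(tert-butyldimethylsilyloxy)-2-methylbut-1-en-1-yl]dimethylaluminate | [Li+].CCCC[Al-](C)(C)/C=C(\C)CCO[Si](C)(C)C(C)(C)C | intermediate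
23 | (E)-6-(tert-butyldimethylsilyloxy)-4-methylhex-3-en-1-ol | OCC/C=C(\C)CCO[Si](C)(C)C(C)(C)C | intermediate
24 | (E)-6-(tert-butyldimethylsilyloxy)-4-methylhex-3-en-1-yl pivalate | CC(C)(C)C(=O)OCC/C=C(\C)CCO[Si](C)(C)C(C)(C)C | intermediate
25 | (E)-6-hydroxy-4-methylhex-3-en-1-yl pivalate | CC(C)(C)C(=O)OCC/C=C(\C)CCO | intermediate
26 | (E)-4-methyl-6-oxohex-3-en-1-yl pivalate | CC(C)(C)C(=O)OCC/C=C(\C)CC=O | intermediate
27 | (M)-allenylindium(III) iodide methanesulfonate: In on C9 (which also bears CH2OTES), C1 central, C2 bearing H and the (C1′) CH(CH2OPMB)CH2CH2CH=CMe2 group | [H]C([C@H](CCC=C(C)C)COCc1ccc(OC)cc1)=[C@]=C([In](I)OS(C)(=O)=O)CO[Si](CC)(CC)CC | intermediate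
28 | open-chain anti adduct (C1′S,C2R,C3S; 5E): PivO–C8H2–C7H2–C6H=C5(Me)–C4H2–C3H(OH)–C2H[C1′H(CH2OPMB)CH2CH2CH=CMe2]–C1≡C9–C12H2OTES | CC(C)(C)C(=O)OCC/C=C(\C)C[C@H](O)[C@H]([C@H](CCC=C(C)C)COCc1ccc(OC)cc1)C#CCO[Si](CC)(CC)CC | intermediate
29 | C3–OTBS ether of 28 (C12–OTES, C8–OPiv) | CC(C)(C)C(=O)OCC/C=C(\C)C[C@H](O[Si](C)(C)C(C)(C)C)[C@H]([C@H](CCC=C(C)C)COCc1ccc(OC)cc1)C#CCO[Si](CC)(CC)CC | intermediate
30 | C12 propargylic alcohol (C3–OTBS, C8–OPiv, C1≡C9) | CC(C)(C)C(=O)OCC/C=C(\C)C[C@H](O[Si](C)(C)C(C)(C)C)[C@H]([C@H](CCC=C(C)C)COCc1ccc(OC)cc1)C#CCO | intermediate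
31 | (Z)-C9 tributylstannyl alkene (Sn cis to C2 across C1=C9), C12–OH, C8–OPiv | CC(C)(C)C(=O)OCC/C=C(\C)C[C@H](O[Si](C)(C)C(C)(C)C)[C@H]([C@H](CCC=C(C)C)COCc1ccc(OC)cc1)/C=C(\[Sn](CCCC)(CCCC)CCCC)CO | intermediate
32 | (Z)-C9 iodoalkene (I cis to C2), C12–OH, C8–OPiv | CC(C)(C)C(=O)OCC/C=C(\C)C[C@H](O[Si](C)(C)C(C)(C)C)[C@H]([C@H](CCC=C(C)C)COCc1ccc(OC)cc1)/C=C(\I)CO | intermediate
33 | (Z)-C9 iodoalkene, C12–OTIPS, C8–OPiv | CC(C)(C)C(=O)OCC/C=C(\C)C[C@H](O[Si](C)(C)C(C)(C)C)[C@H]([C@H](CCC=C(C)C)COCc1ccc(OC)cc1)/C=C(\I)CO[Si](C(C)C)(C(C)C)C(C)C | intermediate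
34 | (Z)-C9 iodoalkene, C12–OTIPS, C8–OH | OCC/C=C(\C)C[C@H](O[Si](C)(C)C(C)(C)C)[C@H]([C@H](CCC=C(C)C)COCc1ccc(OC)cc1)/C=C(\I)CO[Si](C(C)C)(C(C)C)C(C)C | intermediate
35 | (Z)-C9 iodoalkene, C12–OTIPS, C8 aldehyde | O=CC/C=C(\C)C[C@H](O[Si](C)(C)C(C)(C)C)[C@H]([C@H](CCC=C(C)C)COCc1ccc(OC)cc1)/C=C(\I)CO[Si](C(C)C)(C(C)C)C(C)C | intermediate
36 | C9 alkenylchromium(III) dichloride of 35 | O=CC/C=C(\C)C[C@H](O[Si](C)(C)C(C)(C)C)[C@H]([C@H](CCC=C(C)C)COCc1ccc(OC)cc1)/C=C(\[Cr](Cl)Cl)CO[Si](C(C)C)(C(C)C)C(C)C | intermediate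
37 | nine-membered ring dienol, both C8 epimers: ring C1–C9 with (Z)-C9=C1 and (E)-C5=C6, C8–OH, C3–OTBS (3S), C2 side chain (2S,1′S), C9–CH2OTIPS | OC1C/C=C(\C)C[C@H](O[Si](C)(C)C(C)(C)C)[C@H]([C@H](CCC=C(C)C)COCc2ccc(OC)cc2)/C=C1/CO[Si](C(C)C)(C(C)C)C(C)C | intermediate
38 | ring dienone (C8=O conjugated with (Z)-C9=C1) | O=C1C/C=C(\C)C[C@H](O[Si](C)(C)C(C)(C)C)[C@H]([C@H](CCC=C(C)C)COCc2ccc(OC)cc2)/C=C1/CO[Si](C(C)C)(C(C)C)C(C)C | intermediate
39 | (8S)-ring dienol | O[C@H]1C/C=C(\C)C[C@H](O[Si](C)(C)C(C)(C)C)[C@H]([C@H](CCC=C(C)C)COCc2ccc(OC)cc2)/C=C1/CO[Si](C(C)C)(C(C)C)C(C)C | intermediate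
40 | potassium (8S)-alkoxide of 39 | [K+].[O-][C@H]1C/C=C(\C)C[C@H](O[Si](C)(C)C(C)(C)C)[C@H]([C@H](CCC=C(C)C)COCc2ccc(OC)cc2)/C=C1/CO[Si](C(C)C)(C(C)C)C(C)C | intermediate
41 | (8S)-C8 (tributylstannyl)methyl ether of the ring dienol (key-step precursor) | CCCC[Sn](CCCC)(CCCC)CO[C@H]1C/C=C(\C)C[C@H](O[Si](C)(C)C(C)(C)C)[C@H]([C@H](CCC=C(C)C)COCc2ccc(OC)cc2)/C=C1/CO[Si](C(C)C)(C(C)C)C(C)C | intermediate
42 | (8S)-C8 lithiomethyl ether | [Li]CO[C@H]1C/C=C(\C)C[C@H](O[Si](C)(C)C(C)(C)C)[C@H]([C@H](CCC=C(C)C)COCc2ccc(OC)cc2)/C=C1/CO[Si](C(C)C)(C(C)C)C(C)C | intermediate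
43 | C10 alcohol (key-step product): ring with C1–CH2OH (1R), C2 side chain (2R,1′S), C3–OTBS (3S), (5E)-C5=C6, (8E)-C8=C9, C9–CH2OTIPS, C11–OPMB | COc1ccc(COC[C@@H](CCC=C(C)C)[C@H]2[C@@H](O[Si](C)(C)C(C)(C)C)C/C(C)=C/C/C=C(/CO[Si](C(C)C)(C(C)C)C(C)C)[C@@H]2CO)cc1 | intermediate
44 | C10–OTES ether of 43 | COc1ccc(COC[C@@H](CCC=C(C)C)[C@H]2[C@@H](O[Si](C)(C)C(C)(C)C)C/C(C)=C/C/C=C(/CO[Si](C(C)C)(C(C)C)C(C)C)[C@@H]2CO[Si](CC)(CC)CC)cc1 | intermediate
45 | C11 alcohol (C10–OTES, C12–OTIPS, C3–OTBS) | OC[C@@H](CCC=C(C)C)[C@H]1[C@@H](O[Si](C)(C)C(C)(C)C)C/C(C)=C/C/C=C(/CO[Si](C(C)C)(C(C)C)C(C)C)[C@@H]1CO[Si](CC)(CC)CC | intermediate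
46 | C11 acetate (C10–OTES, C12–OTIPS, C3–OTBS) | CC(=O)OC[C@@H](CCC=C(C)C)[C@H]1[C@@H](O[Si](C)(C)C(C)(C)C)C/C(C)=C/C/C=C(/CO[Si](C(C)C)(C(C)C)C(C)C)[C@@H]1CO[Si](CC)(CC)CC | intermediate
47 | C11 acetate C3,C10,C12-triol | CC(=O)OC[C@@H](CCC=C(C)C)[C@H]1[C@@H](O)C/C(C)=C/C/C=C(/CO)[C@@H]1CO | intermediate
48 | CNP0284729.1: (1R,2R,3S,1′S,5E,8E) ring with C1–CHO, C9–CHO, C3–OH, C5–Me and C2–CH(CH2OAc)CH2CH2CH=CMe2 | CC(=O)OC[C@@H](CCC=C(C)C)[C@H]1[C@@H](O)C/C(C)=C/C/C=C(/C=O)[C@@H]1C=O | target

**Totals**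
Total steps: 30. Longest linear sequence: 24 steps (steps 1–3, 6–9 and 14–30, from 5-bromo-2-methylpent-2-ene).

**Steps most likely to fail**

Step 21 (nine-membered ring closure). Transannular strain may slow the intramolecular addition so that protodeiodination, intermolecular coupling or migration of the β,γ-olefin of the aldehyde into conjugation compete. The fallback sets out from 31 and returns at 38. Stannane 31 is isolated instead of being iodinated and is silylated (TIPSOTf, 2,6-lutidine) to the stannane TIPS ether F1. DIBAL-H frees the C8 stannyl alcohol F2, Dess–Martin oxidation gives the stannyl aldehyde F3, and Pinnick oxidation gives the stannyl acid F4. 1-Chloro-N,N,2-trimethylprop-1-en-1-amine converts it into the stannyl acid chloride F5. This is added slowly to Pd2(dba)3/tri(2-furyl)phosphine in toluene at high dilution. The intramolecular Stille acylation forms the same C8–C9 bond at the ketone level under neutral conditions and gives enone 38 directly, so step 22 falls away.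

Step 25 (key rearrangement). The lithiomethyl ether may undergo [1,2]-migration or simply be protonated to the methyl ether if the ring conformation keeps the carbanion away from C1; the stannylmethylation that feeds it may also be sluggish. The fallback sets out from 39 and returns at 43, keeping the same C1–C bond formation from the C8 oxygen. O-Alkylation with tert-butyl bromoacetate (NaH, Bu4NI, THF) gives the C8 glycolate ether F6. LDA at −78 °C triggers the ester-enolate [2,3]-Wittig rearrangement on the same face to the α-hydroxy ester F7 (carbinol epimers, of no consequence). LiAlH4 gives the 1,2-diol F8, NaIO4 cleaves it to the C10 aldehyde F9, and NaBH4 added to the same flask gives 43.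

Step 14 (fragment union). Oxidative addition to the hindered, α-branched mesylate may be slow, the allenylmetal may be lost by elimination across the CH2OTES carbon, and the anti preference may erode. The fallback sets out from 18 and returns at 28. Methyl chloroformate/pyridine gives the propargylic methyl carbonate F10. Copper(I)-catalysed anti SN2′ borylation (CuOt-Bu, Xantphos, B2pin2, THF) gives the isolable (P)-allenylboronate F11. Heating F11 with aldehyde 26 in toluene should give 28 through a closed six-membered B–O transition state with the same C2 and anti C3 configuration, without palladium or indium.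

**Further compounds**
F1 | step 21 | TIPS ether of stannane 31 (C9–SnBu3, C12–OTIPS, C8–OPiv) | CC(C)(C)C(=O)OCC/C=C(\C)C[C@H](O[Si](C)(C)C(C)(C)C)[C@H]([C@H](CCC=C(C)C)COCc1ccc(OC)cc1)/C=C(\[Sn](CCCC)(CCCC)CCCC)CO[Si](C(C)C)(C(C)C)C(C)C
F2 | step 21 | C8 stannyl alcohol | OCC/C=C(\C)C[C@H](O[Si](C)(C)C(C)(C)C)[C@H]([C@H](CCC=C(C)C)COCc1ccc(OC)cc1)/C=C(\[Sn](CCCC)(CCCC)CCCC)CO[Si](C(C)C)(C(C)C)C(C)C
F3 | step 21 | C8 stannyl aldehyde | O=CC/C=C(\C)C[C@H](O[Si](C)(C)C(C)(C)C)[C@H]([C@H](CCC=C(C)C)COCc1ccc(OC)cc1)/C=C(\[Sn](CCCC)(CCCC)CCCC)CO[Si](C(C)C)(C(C)C)C(C)C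
F4 | step 21 | C8 stannyl carboxylic acid | OC(=O)C/C=C(\C)C[C@H](O[Si](C)(C)C(C)(C)C)[C@H]([C@H](CCC=C(C)C)COCc1ccc(OC)cc1)/C=C(\[Sn](CCCC)(CCCC)CCCC)CO[Si](C(C)C)(C(C)C)C(C)C
F5 | step 21 | C8 stannyl acid chloride | ClC(=O)C/C=C(\C)C[C@H](O[Si](C)(C)C(C)(C)C)[C@H]([C@H](CCC=C(C)C)COCc1ccc(OC)cc1)/C=C(\[Sn](CCCC)(CCCC)CCCC)CO[Si](C(C)C)(C(C)C)C(C)C
F6 | step 25 | C8 tert-butyl glycolate ether of 39 | CC(C)(C)OC(=O)CO[C@H]1C/C=C(\C)C[C@H](O[Si](C)(C)C(C)(C)C)[C@H]([C@H](CCC=C(C)C)COCc2ccc(OC)cc2)/C=C1/CO[Si](C(C)C)(C(C)C)C(C)C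
F7 | step 25 | C1 α-hydroxy tert-butyl ester (carbinol epimers) | COc1ccc(COC[C@@H](CCC=C(C)C)[C@H]2[C@@H](O[Si](C)(C)C(C)(C)C)C/C(C)=C/C/C=C(/CO[Si](C(C)C)(C(C)C)C(C)C)[C@@H]2C(O)C(=O)OC(C)(C)C)cc1
F8 | step 25 | C1 1,2-diol (carbinol epimers) | COc1ccc(COC[C@@H](CCC=C(C)C)[C@H]2[C@@H](O[Si](C)(C)C(C)(C)C)C/C(C)=C/C/C=C(/CO[Si](C(C)C)(C(C)C)C(C)C)[C@@H]2C(O)CO)cc1
F9 | step 25 | C10 aldehyde | COc1ccc(COC[C@@H](CCC=C(C)C)[C@H]2[C@@H](O[Si](C)(C)C(C)(C)C)C/C(C)=C/C/C=C(/CO[Si](C(C)C)(C(C)C)C(C)C)[C@@H]2C=O)cc1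
F10 | step 14 | propargylic methyl carbonate of 18 | CC[Si](CC)(CC)OCC#C[C@@H](OC(=O)OC)[C@H](CCC=C(C)C)COCc1ccc(OC)cc1
F11 | step 14 | (P)-allenyl pinacolboronate (B on C9) | [H]C([C@H](CCC=C(C)C)COCc1ccc(OC)cc1)=[C@]=C(B1OC(C)(C)C(C)(C)O1)CO[Si](CC)(CC)CC
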